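Compound numbers refer to the compound list after the steps.

## Analysis of the target

The target (19) is an open-chain bis(bibenzyl): four benzene rings joined in the order A–CH2CH2–B–O–C–CH2CH2–D, with no ring fusion and no macrocycle. Ring A is a phenol with the bridge on C1, the hydroxyl on C3 and an unsubstituted C2 between them. Ring B is a para-phenylene carrying the bridge and the ether oxygen. Ring C is 1,2,4-trisubstituted, with its hydroxyl ortho to the aryloxy group and para to the second bridge, and ring D is a hydroquinone substituted at C2. There are no stereocentres and no double-bond geometry, so the molecule is achiral and nothing has to be related stereochemically. The sensitive parts are the hydroquinone of ring D, which air oxidises to the quinone (fastest under base), and the electron-rich rings C and D, which are open to electrophilic halogenation and oxidation; the diaryl ether itself is robust. The difficulty is one of regiochemistry and differentiation: two nearly identical ethylene bridges must be installed separately on an unsymmetrical diaryl ether, and four phenolic oxygens in three different environments must be carried through. The plan rests on the 1,3-relationship in ring A between the hydroxyl carbon and the bridge carbon across a bare carbon. That is the pattern left when a 6-alkylsalicylic acid loses its carboxyl group, and a 6-alkylsalicylate is the aromatised form of the cyclohexenone that an acetoacetic ester and a 2-alkenal give by Michael addition and aldol closure.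

## Retrosynthetic reasoning

**19 ⇒ 18.** The three O–CH3 bonds on rings C and D are restored first. The hydroquinone and the guaiacol-type phenol are too oxidisable and too nucleophilic to carry through C–C bond formation, and methyl ethers survive everything that precedes. The ring A hydroxyl needs no mask because it is created late. The forward step has to cleave three methyl ethers without touching the diaryl ether.

**18 ⇒ 17 ⇒ 16.** A carboxyl group is put back on the ring A carbon that lies between the hydroxyl carbon and the bridge carbon. The 3-alkylphenol 18 thus becomes the 6-alkylsalicylic acid 17 and its ethyl ester 16. This turns a 1,3-disubstituted arene, which has no obvious ring-forming retron, into a 1,2,3-trisubstituted one that maps onto an acetoacetate unit. Forward, the ester must be hydrolysed and the acid must lose CO2.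

**16 ⇒ 14.** Ring A is taken back by two hydrogens to the cyclohexenone β-keto ester 14. The ketone oxygen of 14 is the future phenol oxygen, C1 carries the ester and C6 the bridge. Forward, a dehydrogenation is needed that spares the electron-rich rings C and D.

**14 ⇒ 10 + 11.** The C1–C6 bond and the C3=C4 bond of 14 are cut. These are the two bonds whose formation is polarity-matched: C1 is the doubly activated carbon of ethyl acetoacetate 11 and C6 the β-carbon of enal 10, while C3 is the acetyl methyl carbon and C4 the aldehyde carbon. Cutting here leaves a four-carbon commodity and an enal in which rings B, C and D are complete and act only as spectators. Forward, conjugate addition must win over carbonyl addition, and the ring must close through the methyl group.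

**10 ⇒ 9 ⇒ 8.** The C2=C3 double bond of the enal is cut as a two-carbon Wittig homologation of aldehyde 9, and 9 is the partial-reduction product of methyl ester 8. The three-carbon chain on ring B therefore comes from a propanoate, whose carbonyl carbon ends as C6 of ring A.

**8 ⇒ 7 ⇒ 5 + 2.** The bridge between rings C and D is cut at the benzylic carbon next to ring C, through stilbene 7. Forward this is a Wittig reaction between aldehyde 5 and ylide 6, generated from phosphonium salt 2, followed by hydrogenation. This avoids organometallic reagents in the presence of the ester, and the alkene geometry does not matter.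

**5 ⇒ 3 + 4.** The diaryl ether is cut at the bond between oxygen and ring C. Phenol 3 brings ring B with its propanoate chain; bromide 4 brings ring C with the formyl handle and the methoxy group already in the right places. The other C–O bond would pair a hindered guaiacol-type nucleophile with an unactivated halide and gains nothing. Forward, a copper-catalysed Ullmann etherification must tolerate an aldehyde and an ester.

**2 ⇒ 1.** The C–P bond of 2 is cut back to benzylic alcohol 1.

## Alternatives that were turned down

**Alternative 1:** The two aryl–C bonds of the bridges, at ring B and at ring C, are cut as aryl–alkyne bonds around a preformed diaryl ether. Forward, 4-bromo-2-(4-iodophenoxy)-1-methoxybenzene A1 would undergo two Sonogashira couplings in one flask under palladium/copper catalysis: first at the C–I bond with 3-ethynylanisole A2, then at the C–Br bond with 2-ethynyl-1,4-dimethoxybenzene A3. This gives the bis(diarylalkyne) A4, which is hydrogenated and demethylated.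

- For it: it is highly convergent, the three fragments are simple, and the reactivity gap between iodide and bromide orders the couplings without protecting groups. The whole route would be about half as long as the chosen one. On step economy it is clearly the stronger plan.
- Against it: the second coupling is at a bromide para to a methoxy group, where oxidative addition is slow. The heating it needs invites alkyne homocoupling and attack of residual A2 at the bromide. A1 must also be made with two different halogens intact, which rules out a copper-catalysed etherification in the presence of the aryl iodide and forces a detour. No ring is built.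
- Comparison: the chosen strategy is longer. In exchange it has no late transition-metal C–C coupling on an electron-rich haloarene, and the oxygen pattern of ring A is fixed by connectivity. It also passes through the carboxylated compounds 16 and 17, which are of interest as biogenetic relatives of the target.

**Alternative 2:** Ring B is disconnected across two of its C–C bonds. Forward, methyl coumalate A5 and the aryl ethynyl ether A6 (the ethynyl ether of the ring C phenol with ring D attached) would undergo an inverse-demand [4+2] cycloaddition followed by decarboxylative cycloreversion, giving the methyl 4-aryloxybenzoate A7.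

- For it: the diaryl ether oxygen is introduced without a metal, and the polarisation of both partners should give the para isomer.
- Against it: the ring being built is a plain para-phenylene that can be bought. Aryl ethynyl ethers need a multistep, strongly basic preparation and are heat-sensitive. A7 carries only one carbon at ring B, so reduction, a benzylic Wittig reaction and a hydrogenation are still needed to attach ring A.
- Comparison: it matches the chosen route in making a ring that is commercially available in other forms, and it is stronger only in avoiding the Ullmann step. The chosen annulation uses stable partners and a precedented carbonyl condensation, and its by-product chemistry (the carboxyl group) is put to use rather than discarded at once.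

**Alternative 3:** Ring C is disconnected across two C–C bonds into a three-carbon ketone and a three-carbon electrophile. Forward, the aryloxyacetone A8 (rings A and B attached) would condense through both α-carbons with the two termini of the 2-alkyl vinamidinium salt A9 (ring D attached), losing both amino groups, to give phenol A10.

- For it: it builds the most highly substituted ring with regiochemistry dictated by connectivity. The ether oxygen comes from a simple phenol alkylation, and the ring C hydroxyl is delivered free and distinct from the other oxygens. It is more convergent than the chosen route and stronger in that respect.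
- Against it: this benzannulation is established mainly for 2-aryl or 2-heteroatom vinamidinium salts and activated ketones. A 2-alkyl salt is less electrophilic and can be deprotonated at its side chain. The ketone has two different enolisable sites, both of which must react, the second in a demanding ring closure under strong base and heat.
- Comparison: the chosen strategy gives up convergence, but its key step is a known reaction on the same substrate class (2-alkenals with acetoacetates), so the main uncertainty is confined to a well-understood step.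

Key step: step 7

Remark on the chemistry: 14 is written as the racemic trans keto tautomer. It will equilibrate with its enol and its cis epimer, which is immaterial because both sp3 centres are erased in step 8. PPh3·HBr, Ph3P=CHCHO and PhNMe3Br3 are taken to be purchased reagents.

## Route

**Step 1**
Reactants: 1 2,5-dimethoxybenzyl alcohol
Product: 2 (2,5-dimethoxybenzyl)triphenylphosphonium bromide
Conditions: PPh3·HBr (1.05 equiv), MeCN, reflux
Reagents that add atoms: triphenylphosphine hydrobromide, [Br-].[PH+](c1ccccc1)(c1ccccc1)c1ccccc1
Why: The electron-rich benzylic alcohol ionises under HBr and the benzylic bromide or cation is captured by triphenylphosphine, a direct alcohol-to-phosphonium salt conversion that works best on methoxy-substituted benzyl alcohols.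

**Step 2**
Reactants: 3 methyl 3-(4-hydroxyphenyl)propanoate; 4 3-bromo-4-methoxybenzaldehyde
Product: 5 methyl 3-[4-(5-formyl-2-methoxyphenoxy)phenyl]propanoate
Conditions: CuI (10 mol%), N,N-dimethylglycine·HCl (30 mol%), Cs2CO3 (2 equiv), 1,4-dioxane, 100 °C, under argon
Reagents that add atoms: none
Why: Ligand-accelerated Ullmann diaryl ether synthesis; the unhindered, electron-rich phenoxide of 3 couples with the bromide of 4, whose meta-formyl group offsets the ortho-methoxy donor, and the anhydrous carbonate leaves the non-enolisable aldehyde and the methyl ester alone.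

**Step 3**
Reactants: 5 methyl 3-[4-(5-formyl-2-methoxyphenoxy)phenyl]propanoate; 2 (2,5-dimethoxybenzyl)triphenylphosphonium bromide
Product: 7 methyl 3-(4-{5-[2-(2,5-dimethoxyphenyl)ethenyl]-2-methoxyphenoxy}phenyl)propanoate (E/Z mixture), via ylide 6 (not isolated)
Conditions: K2CO3 (3 equiv), 18-crown-6 (0.1 equiv), CH2Cl2, reflux
Reagents that add atoms: none
Why: Wittig olefination with a semi-stabilised benzylic ylide under solid–liquid phase-transfer conditions, which are mild enough for the methyl ester; the E/Z mixture is of no concern because the double bond is saturated in the next step.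

**Step 4**
Reactants: 7 methyl 3-(4-{5-[2-(2,5-dimethoxyphenyl)ethenyl]-2-methoxyphenoxy}phenyl)propanoate (E/Z mixture)
Product: 8 methyl 3-(4-{5-[2-(2,5-dimethoxyphenyl)ethyl]-2-methoxyphenoxy}phenyl)propanoate
Conditions: H2 (1 atm), 10% Pd/C, EtOAc, rt
Reagents that add atoms: none
Why: Heterogeneous catalytic hydrogenation of a stilbene; the ester, methyl ethers and diaryl ether are inert and there is no benzylic C–O bond to cleave.

**Step 5**
Reactants: 8 methyl 3-(4-{5-[2-(2,5-dimethoxyphenyl)ethyl]-2-methoxyphenoxy}phenyl)propanoate
Product: 9 3-(4-{5-[2-(2,5-dimethoxyphenyl)ethyl]-2-methoxyphenoxy}phenyl)propanal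
Conditions: iBu2AlH (1.1 equiv), CH2Cl2, −78 °C; MeOH, then aq. potassium sodium tartrate (KNaC4H4O6)
Reagents that add atoms: none
Why: Partial reduction of a methyl ester; the aluminium-bound tetrahedral hemiacetal persists at −78 °C and releases the aldehyde only on work-up, and no other reducible group is present.

**Step 6**
Reactants: 9 3-(4-{5-[2-(2,5-dimethoxyphenyl)ethyl]-2-methoxyphenoxy}phenyl)propanal
Product: 10 (2E)-5-(4-{5-[2-(2,5-dimethoxyphenyl)ethyl]-2-methoxyphenoxy}phenyl)pent-2-enal
Conditions: Ph3P=CHCHO (1.1 equiv), toluene, 80 °C
Reagents that add atoms: (triphenylphosphoranylidene)acetaldehyde, O=CC=P(c1ccccc1)(c1ccccc1)c1ccccc1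
Why: Wittig reaction with a formyl-stabilised ylide, which gives the E-alkene under thermodynamic control of the oxaphosphetane; the saturated aldehyde 9 is more electrophilic than the conjugated product, so near-stoichiometric ylide should stop after one homologation.

**Step 7**
Reactants: 10 (2E)-5-(4-{5-[2-(2,5-dimethoxyphenyl)ethyl]-2-methoxyphenoxy}phenyl)pent-2-enal; 11 ethyl acetoacetate
Product: 14 ethyl (1RS,6SR)-6-[2-(4-{5-[2-(2,5-dimethoxyphenyl)ethyl]-2-methoxyphenoxy}phenyl)ethyl]-2-oxocyclohex-3-ene-1-carboxylate (racemic trans), via Michael adduct 12 (not isolated), via aldol 13 (not isolated)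
Conditions: 11 (1.5 equiv), NaOEt (0.2 equiv), EtOH, 0 °C → rt, slow addition of 10; AcOH; then TsOH·H2O (0.2 equiv), toluene, 80 °C
Reagents that add atoms: none
Why: Catalytic ethoxide forms the stabilised enolate of 11, which adds through its doubly activated carbon to C3 of enal 10 (Michael addition) to give keto aldehyde 12, in equilibrium with its lactol. Enolisation of the acetyl group toward its methyl carbon and attack on the aldehyde then closes the carbocycle as aldol 13, a 6-(enolendo)-exo-trig closure and the only one open to 12, since the other enolisable positions could only form four-membered rings. Acid-catalysed loss of water with TsOH makes the sequence irreversible and puts the new C3=C4 double bond in conjugation with the ketone. The closest known reaction type is the alkoxide-mediated Michael–aldol annulation of acetoacetic esters with 2-alkenals to 6-alkyl-2-oxocyclohex-3-enecarboxylates, the classical entry to 6-alkylsalicylates. The sp3 centres C1 and C6 are formed without external control (C1 epimerises through the enol toward trans) and both are erased in step 8, so no selectivity is required of them. The step does need conjugate over carbonyl addition and single over double addition: reversible carbonyl addition of the soft β-dicarbonyl anion funnels material to the conjugate adduct, while excess 11, slow addition of 10 and low temperature hold back a second Michael addition and γ-deprotonation of the enal. Regiochemistry follows from connectivity: the ketone oxygen sits on C2 next to the ester carbon C1 and the bridge on C6, so hydroxyl and bridge end up 1,3 once the carboxyl is lost.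

**Step 8**
Reactants: 14 ethyl (1RS,6SR)-6-[2-(4-{5-[2-(2,5-dimethoxyphenyl)ethyl]-2-methoxyphenoxy}phenyl)ethyl]-2-oxocyclohex-3-ene-1-carboxylate
Product: 16 ethyl 2-[2-(4-{5-[2-(2,5-dimethoxyphenyl)ethyl]-2-methoxyphenoxy}phenyl)ethyl]-6-hydroxybenzoate, via bromo keto ester 15 (not isolated)
Conditions: PhNMe3Br3 (1.0 equiv), THF, 0 °C; then DBU (2.5 equiv), 0 °C → rt
Reagents that add atoms: none
Why: Bromination–dehydrobromination aromatisation of a 2-oxocyclohex-3-enecarboxylate; the enol of the β-keto ester takes up bromine at C1 from the mild tribromide faster than the methoxyarenes or the electron-poor C3=C4 bond react, and base-induced loss of HBr across C1–C6 gives a cross-conjugated dienone that tautomerises at once to the salicylate.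

**Step 9**
Reactants: 16 ethyl 2-[2-(4-{5-[2-(2,5-dimethoxyphenyl)ethyl]-2-methoxyphenoxy}phenyl)ethyl]-6-hydroxybenzoate
Product: 17 2-[2-(4-{5-[2-(2,5-dimethoxyphenyl)ethyl]-2-methoxyphenoxy}phenyl)ethyl]-6-hydroxybenzoic acid
Conditions: KOH (10 equiv), aq. DMSO, 100 °C; then aq. HCl
Reagents that add atoms: potassium hydroxide, [K+].[OH-]
Why: Saponification of a di-ortho-substituted benzoate, which needs excess hydroxide in a dipolar solvent at elevated temperature; aryl methyl ethers and the diaryl ether are inert to these conditions.

**Step 10**
Reactants: 17 2-[2-(4-{5-[2-(2,5-dimethoxyphenyl)ethyl]-2-methoxyphenoxy}phenyl)ethyl]-6-hydroxybenzoic acid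
Product: 18 3-[2-(4-{5-[2-(2,5-dimethoxyphenyl)ethyl]-2-methoxyphenoxy}phenyl)ethyl]phenol
Conditions: quinoline, 200 °C, under argon
Reagents that add atoms: none
Why: Thermal protodecarboxylation of a salicylic acid through ipso-protonation of its keto tautomer, eased by the relief of strain between the carboxyl and the ortho-alkyl group, as in the conversion of anacardic acids into cardanols.

**Step 11**
Reactants: 18 3-[2-(4-{5-[2-(2,5-dimethoxyphenyl)ethyl]-2-methoxyphenoxy}phenyl)ethyl]phenol
Product: 19 2-[2-(4-hydroxy-3-{4-[2-(3-hydroxyphenyl)ethyl]phenoxy}phenyl)ethyl]benzene-1,4-diol (target)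
Conditions: BBr3 (6 equiv), CH2Cl2, −78 °C → rt; then H2O, aq. Na2S2O4
Reagents that add atoms: none
Why: Lewis-acid demethylation in which bromide attacks the methyl carbon of each boron-complexed ether; the diaryl ether has only sp2 C–O bonds and is not cleaved, and the reductive work-up keeps the hydroquinone of ring D from oxidising.

## Compound list

1 | 2,5-dimethoxybenzyl alcohol | COc1ccc(OC)c(CO)c1 | starting material
2 | (2,5-dimethoxybenzyl)triphenylphosphonium bromide | [Br-].COc1ccc(OC)c(C[P+](c2ccccc2)(c2ccccc2)c2ccccc2)c1 | intermediate
3 | methyl 3-(4-hydroxyphenyl)propanoate | COC(=O)CCc1ccc(O)cc1 | starting material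
4 | 3-bromo-4-methoxybenzaldehyde | COc1ccc(C=O)cc1Br | starting material
5 | methyl 3-[4-(5-formyl-2-methoxyphenoxy)phenyl]propanoate | COC(=O)CCc1ccc(Oc2cc(C=O)ccc2OC)cc1 | intermediate
6 | (2,5-dimethoxybenzylidene)triphenylphosphorane (ylide) | COc1ccc(OC)c(C=P(c2ccccc2)(c2ccccc2)c2ccccc2)c1 | intermediate (not isolated)
7 | methyl 3-(4-{5-[2-(2,5-dimethoxyphenyl)ethenyl]-2-methoxyphenoxy}phenyl)propanoate, E/Z mixture | COC(=O)CCc1ccc(Oc2cc(C=Cc3cc(OC)ccc3OC)ccc2OC)cc1 | intermediate
8 | methyl 3-(4-{5-[2-(2,5-dimethoxyphenyl)ethyl]-2-methoxyphenoxy}phenyl)propanoate | COC(=O)CCc1ccc(Oc2cc(CCc3cc(OC)ccc3OC)ccc2OC)cc1 | intermediate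
9 | 3-(4-{5-[2-(2,5-dimethoxyphenyl)ethyl]-2-methoxyphenoxy}phenyl)propanal | O=CCCc1ccc(Oc2cc(CCc3cc(OC)ccc3OC)ccc2OC)cc1 | intermediate
10 | (2E)-5-(4-{5-[2-(2,5-dimethoxyphenyl)ethyl]-2-methoxyphenoxy}phenyl)pent-2-enal | O=C/C=C/CCc1ccc(Oc2cc(CCc3cc(OC)ccc3OC)ccc2OC)cc1 | intermediate
11 | ethyl acetoacetate | CCOC(=O)CC(C)=O | starting material
12 | ethyl 2-acetyl-5-(4-{5-[2-(2,5-dimethoxyphenyl)ethyl]-2-methoxyphenoxy}phenyl)-3-(2-oxoethyl)pentanoate, diastereomer mixture | CCOC(=O)C(C(C)=O)C(CC=O)CCc1ccc(Oc2cc(CCc3cc(OC)ccc3OC)ccc2OC)cc1 | intermediate (not isolated)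
13 | ethyl 6-[2-(4-{5-[2-(2,5-dimethoxyphenyl)ethyl]-2-methoxyphenoxy}phenyl)ethyl]-4-hydroxy-2-oxocyclohexane-1-carboxylate, diastereomer mixture | CCOC(=O)C1C(=O)CC(O)CC1CCc1ccc(Oc2cc(CCc3cc(OC)ccc3OC)ccc2OC)cc1 | intermediate (not isolated)
14 | ethyl (1RS,6SR)-6-[2-(4-{5-[2-(2,5-dimethoxyphenyl)ethyl]-2-methoxyphenoxy}phenyl)ethyl]-2-oxocyclohex-3-ene-1-carboxylate, racemic trans (one enantiomer drawn) | CCOC(=O)[C@@H]1C(=O)C=CC[C@H]1CCc1ccc(Oc2cc(CCc3cc(OC)ccc3OC)ccc2OC)cc1 | intermediate
15 | ethyl 1-bromo-6-[2-(4-{5-[2-(2,5-dimethoxyphenyl)ethyl]-2-methoxyphenoxy}phenyl)ethyl]-2-oxocyclohex-3-ene-1-carboxylate, diastereomer mixture | CCOC(=O)C1(Br)C(=O)C=CCC1CCc1ccc(Oc2cc(CCc3cc(OC)ccc3OC)ccc2OC)cc1 | intermediate (not isolated)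
16 | ethyl 2-[2-(4-{5-[2-(2,5-dimethoxyphenyl)ethyl]-2-methoxyphenoxy}phenyl)ethyl]-6-hydroxybenzoate | CCOC(=O)c1c(O)cccc1CCc1ccc(Oc2cc(CCc3cc(OC)ccc3OC)ccc2OC)cc1 | intermediate
17 | 2-[2-(4-{5-[2-(2,5-dimethoxyphenyl)ethyl]-2-methoxyphenoxy}phenyl)ethyl]-6-hydroxybenzoic acid | OC(=O)c1c(O)cccc1CCc1ccc(Oc2cc(CCc3cc(OC)ccc3OC)ccc2OC)cc1 | intermediate
18 | 3-[2-(4-{5-[2-(2,5-dimethoxyphenyl)ethyl]-2-methoxyphenoxy}phenyl)ethyl]phenol | Oc1cccc(CCc2ccc(Oc3cc(CCc4cc(OC)ccc4OC)ccc3OC)cc2)c1 | intermediate
19 | 2-[2-(4-hydroxy-3-{4-[2-(3-hydroxyphenyl)ethyl]phenoxy}phenyl)ethyl]benzene-1,4-diol | Oc1cccc(CCc2ccc(Oc3cc(CCc4cc(O)ccc4O)ccc3O)cc2)c1 | target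

## Step count and least certain steps

Total: 11 steps. Longest linear sequence: 10 steps (3 and 4 to 19, steps 2 to 11); step 1 is a one-step side branch.

**Step 7 (key step).** The most likely failures are carbonyl (1,2) addition and Knoevenagel-type condensation at the aldehyde, base-induced oligomerisation of the enal through γ-deprotonation, and stalling at the open-chain or lactol stage because the ring-closing methyl group is only weakly acidic. A second conjugate addition to the product is also possible.
Fallback, setting out from 10: the donor is changed to diethyl 3-oxopentanedioate under secondary-amine (iminium) catalysis (pyrrolidine, PhCO2H, toluene, rt). Iminium activation enforces conjugate addition under nearly neutral conditions, and the ring then closes through a doubly activated carbon in a Knoevenagel condensation. This should give diethyl 6-[2-(4-{5-[2-(2,5-dimethoxyphenyl)ethyl]-2-methoxyphenoxy}phenyl)ethyl]-2-oxocyclohex-3-ene-1,3-dicarboxylate F1. Bromination at C1 with PhNMe3Br3 gives the 1-bromo diester F2, and DBU then gives diethyl 4-[2-(4-{5-[2-(2,5-dimethoxyphenyl)ethyl]-2-methoxyphenoxy}phenyl)ethyl]-2-hydroxybenzene-1,3-dicarboxylate F3. Hydrolysis with KOH in aq. DMSO gives the corresponding 2-hydroxybenzene-1,3-dicarboxylic acid F4, whose twofold thermal decarboxylation in quinoline comes back to the route at 18.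

**Step 8.** The risk is electrophilic bromination of rings C and D in competition with enol bromination, or incomplete loss of HBr from 15.
Fallback, setting out from 14: the order of events is reversed so that no halogen is used. Hydrolysis and decarboxylation of the β-keto ester (LiOH, THF/H2O; then aq. HCl, 50 °C) gives 5-[2-(4-{5-[2-(2,5-dimethoxyphenyl)ethyl]-2-methoxyphenoxy}phenyl)ethyl]cyclohex-2-en-1-one F5. Aerobic dehydrogenation catalysed by divalent palladium (Pd(O2CCF3)2, 2-(dimethylamino)pyridine, TsOH, O2, DMSO, 80 °C) then gives the phenol and comes back to the route at 18, bypassing steps 9 and 10.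

**Step 6.** The product is itself an aldehyde, so a second homologation to the dienal can compete, and the enal can isomerise or self-condense on prolonged heating.
Fallback, setting out from 9: Horner–Wadsworth–Emmons olefination with triethyl phosphonoacetate (NaH, THF, 0 °C) gives ethyl (2E)-5-(4-{5-[2-(2,5-dimethoxyphenyl)ethyl]-2-methoxyphenoxy}phenyl)pent-2-enoate F6. Reduction with iBu2AlH (2.2 equiv, −78 °C) gives (2E)-5-(4-{5-[2-(2,5-dimethoxyphenyl)ethyl]-2-methoxyphenoxy}phenyl)pent-2-en-1-ol F7, and allylic oxidation with MnO2 in CH2Cl2 comes back to the route at 10.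

**Step 5.** The tetrahedral intermediate may collapse before the quench, leading to over-reduction to the primary alcohol.
Fallback, setting out from 8: full reduction with LiAlH4 in THF gives 3-(4-{5-[2-(2,5-dimethoxyphenyl)ethyl]-2-methoxyphenoxy}phenyl)propan-1-ol F8, and oxidation with Dess–Martin periodinane (NaHCO3, CH2Cl2) comes back to the route at 9.

**Step 2.** Oxidative addition at the bromide flanked by a methoxy group may be slow, so the coupling can stall and hydrodebromination of 4 can take over.
Fallback, setting out from 2: the ether is made by nucleophilic aromatic substitution after the C–D bridge is in place. Wittig reaction of 2 (KOtBu, 2.2 equiv, THF) with 3-hydroxy-4-methoxybenzaldehyde gives 5-[2-(2,5-dimethoxyphenyl)ethenyl]-2-methoxyphenol F9 (E/Z mixture), and hydrogenation (H2, Pd/C) gives 5-[2-(2,5-dimethoxyphenyl)ethyl]-2-methoxyphenol F10. Displacement of fluoride from 4-fluorobenzaldehyde (K2CO3, DMF, 140 °C) gives 4-{5-[2-(2,5-dimethoxyphenyl)ethyl]-2-methoxyphenoxy}benzaldehyde F11. Wittig reaction with methyl (triphenylphosphoranylidene)acetate gives methyl (2E)-3-(4-{5-[2-(2,5-dimethoxyphenyl)ethyl]-2-methoxyphenoxy}phenyl)prop-2-enoate F12, and hydrogenation (H2, Pd/C) comes back to the route at 8, bypassing steps 2 to 4.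

## Further compounds

F1 | step 7 | diethyl 6-[2-(4-{5-[2-(2,5-dimethoxyphenyl)ethyl]-2-methoxyphenoxy}phenyl)ethyl]-2-oxocyclohex-3-ene-1,3-dicarboxylate (racemic, diastereomer mixture) | CCOC(=O)C1C(=O)C(C(=O)OCC)=CCC1CCc1ccc(Oc2cc(CCc3cc(OC)ccc3OC)ccc2OC)cc1
F2 | step 7 | diethyl 1-bromo-6-[2-(4-{5-[2-(2,5-dimethoxyphenyl)ethyl]-2-methoxyphenoxy}phenyl)ethyl]-2-oxocyclohex-3-ene-1,3-dicarboxylate (diastereomer mixture) | CCOC(=O)C1(Br)C(=O)C(C(=O)OCC)=CCC1CCc1ccc(Oc2cc(CCc3cc(OC)ccc3OC)ccc2OC)cc1
F3 | step 7 | diethyl 4-[2-(4-{5-[2-(2,5-dimethoxyphenyl)ethyl]-2-methoxyphenoxy}phenyl)ethyl]-2-hydroxybenzene-1,3-dicarboxylate | CCOC(=O)c1ccc(CCc2ccc(Oc3cc(CCc4cc(OC)ccc4OC)ccc3OC)cc2)c(C(=O)OCC)c1O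
F4 | step 7 | 4-[2-(4-{5-[2-(2,5-dimethoxyphenyl)ethyl]-2-methoxyphenoxy}phenyl)ethyl]-2-hydroxybenzene-1,3-dicarboxylic acid | OC(=O)c1ccc(CCc2ccc(Oc3cc(CCc4cc(OC)ccc4OC)ccc3OC)cc2)c(C(=O)O)c1O
F5 | step 8 | 5-[2-(4-{5-[2-(2,5-dimethoxyphenyl)ethyl]-2-methoxyphenoxy}phenyl)ethyl]cyclohex-2-en-1-one (racemic) | O=C1C=CCC(CCc2ccc(Oc3cc(CCc4cc(OC)ccc4OC)ccc3OC)cc2)C1
F6 | step 6 | ethyl (2E)-5-(4-{5-[2-(2,5-dimethoxyphenyl)ethyl]-2-methoxyphenoxy}phenyl)pent-2-enoate | CCOC(=O)/C=C/CCc1ccc(Oc2cc(CCc3cc(OC)ccc3OC)ccc2OC)cc1
F7 | step 6 | (2E)-5-(4-{5-[2-(2,5-dimethoxyphenyl)ethyl]-2-methoxyphenoxy}phenyl)pent-2-en-1-ol | OC/C=C/CCc1ccc(Oc2cc(CCc3cc(OC)ccc3OC)ccc2OC)cc1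
F8 | step 5 | 3-(4-{5-[2-(2,5-dimethoxyphenyl)ethyl]-2-methoxyphenoxy}phenyl)propan-1-ol | OCCCc1ccc(Oc2cc(CCc3cc(OC)ccc3OC)ccc2OC)cc1
F9 | step 2 | 5-[2-(2,5-dimethoxyphenyl)ethenyl]-2-methoxyphenol (E/Z mixture) | COc1ccc(C=Cc2cc(OC)ccc2OC)cc1O
F10 | step 2 | 5-[2-(2,5-dimethoxyphenyl)ethyl]-2-methoxyphenol | COc1ccc(CCc2cc(OC)ccc2OC)cc1O
F11 | step 2 | 4-{5-[2-(2,5-dimethoxyphenyl)ethyl]-2-methoxyphenoxy}benzaldehyde | O=Cc1ccc(Oc2cc(CCc3cc(OC)ccc3OC)ccc2OC)cc1
F12 | step 2 | methyl (2E)-3-(4-{5-[2-(2,5-dimethoxyphenyl)ethyl]-2-methoxyphenoxy}phenyl)prop-2-enoate | COC(=O)/C=C/c1ccc(Oc2cc(CCc3cc(OC)ccc3OC)ccc2OC)cc1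
A1 | alternative 1 | 4-bromo-2-(4-iodophenoxy)-1-methoxybenzene | COc1ccc(Br)cc1Oc1ccc(I)cc1
A2 | alternative 1 | 3-ethynylanisole (1-ethynyl-3-methoxybenzene) | C#Cc1cccc(OC)c1
A3 | alternative 1 | 2-ethynyl-1,4-dimethoxybenzene | C#Cc1cc(OC)ccc1OC
A4 | alternative 1 | 2-[(4-methoxy-3-{4-[(3-methoxyphenyl)ethynyl]phenoxy}phenyl)ethynyl]-1,4-dimethoxybenzene | COc1cccc(C#Cc2ccc(Oc3cc(C#Cc4cc(OC)ccc4OC)ccc3OC)cc2)c1
A5 | alternative 2 | methyl coumalate (methyl 2-oxo-2H-pyran-5-carboxylate) | COC(=O)C1=COC(=O)C=C1
A6 | alternative 2 | 4-[2-(2,5-dimethoxyphenyl)ethyl]-2-(ethynyloxy)-1-methoxybenzene | C#COc1cc(CCc2cc(OC)ccc2OC)ccc1OC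
A7 | alternative 2 | methyl 4-{5-[2-(2,5-dimethoxyphenyl)ethyl]-2-methoxyphenoxy}benzoate | COC(=O)c1ccc(Oc2cc(CCc3cc(OC)ccc3OC)ccc2OC)cc1
A8 | alternative 3 | 1-{4-[2-(3-methoxyphenyl)ethyl]phenoxy}propan-2-one | CC(=O)COc1ccc(CCc2cccc(OC)c2)cc1
A9 | alternative 3 | N-{3-(dimethylamino)-2-[2-(2,5-dimethoxyphenyl)ethyl]prop-2-en-1-ylidene}-N-methylmethanaminium hexafluorophosphate (vinamidinium salt) | C[N+](C)=CC(CCc1cc(OC)ccc1OC)=CN(C)C.F[P-](F)(F)(F)(F)F
A10 | alternative 3 | 4-[2-(2,5-dimethoxyphenyl)ethyl]-2-{4-[2-(3-methoxyphenyl)ethyl]phenoxy}phenol | COc1cccc(CCc2ccc(Oc3cc(CCc4cc(OC)ccc4OC)ccc3O)cc2)c1
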